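**Retrosynthetic overview**
- The target is reached by global O-debenzylation of its tri-benzyl ether. The key cut is the ArC(=O)–CH bond: an acyl anion (carbene-bound Breslow intermediate of O-benzylvanillin) adds to an o-quinone methide raised on the free-phenol ring of the lignan. The chiral carbene sets the side-chain stereocentre.
- The o-quinone methide precursor (a benzylic sulfone) comes from a mono-O-benzyl matairesinol with one free phenol, by boron-templated ortho-hydroxyalkylation with (benzyloxy)acetaldehyde.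
- The lactone's C3 benzyl group is introduced by trans-selective enolate alkylation of an (R)-4-benzyl butyrolactone (substrate control).
- That lactone comes from the Stobbe half-ester of O-benzylvanillin and dimethyl succinate; asymmetric hydrogenation sets C4.
- Only one ring is formed, the butyrolactone (step 3); all three arenes are bought as vanillin-type building blocks.

Step 8 uses whichever enantiomer of the triazolium salt gives the (S) centre; both antipodes are sold.

**Route**

Step 1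
Reactants: 1 4-(benzyloxy)-3-methoxybenzaldehyde; 2 dimethyl succinate
Product: 3 (E)-4-[4-(benzyloxy)-3-methoxyphenyl]-3-(methoxycarbonyl)but-3-enoic acid
Conditions: NaOMe (1.3 equiv), MeOH, reflux; then aq. HCl
Reagents that add atoms: none
Why: Stobbe condensation, in which the succinate enolate adds to the aldehyde, the alkoxide closes to a paraconate lactone and E1cB ring opening gives the alkylidene half-ester with the ester on the olefinic carbon.

Step 2
Reactants: 3 (E)-4-[4-(benzyloxy)-3-methoxyphenyl]-3-(methoxycarbonyl)but-3-enoic acid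
Product: 5 (3R)-4-(4-hydroxy-3-methoxyphenyl)-3-(methoxycarbonyl)butanoic acid, via O-benzyl saturated acid 4 (not isolated)
Conditions: [Rh(cod)((S,S)-Et-DuPhos)]BF4 (0.5 mol%; ligand = 1,2-bis[(2S,5S)-2,5-diethylphospholan-1-yl]benzene), NaOMe (10 mol%), H2 (5 bar), MeOH, rt; then 10% Pd/C, H2 (1 bar), rt
Reagents that add atoms: none
Why: Carboxylate-directed asymmetric hydrogenation of an itaconate-type half-ester, where the (S,S)-bisphospholane rhodium catalyst delivers H2 to one olefin face to set the (R) centre (later C4 of the lactone), followed in the same pot by Pd/C hydrogenolysis of the phenolic benzyl ether.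

Step 3
Reactants: 5 (3R)-4-(4-hydroxy-3-methoxyphenyl)-3-(methoxycarbonyl)butanoic acid
Product: 7 (4R)-4-(4-hydroxy-3-methoxybenzyl)dihydrofuran-2(3H)-one, via hydroxy acid 6 (not isolated)
Conditions: KOH (2 equiv), EtOH; CaCl2, NaBH4, −10 °C to rt; then 2 M HCl, 40 °C
Reagents that add atoms: none
Why: Chemoselective ester reduction, since Ca(BH4)2 reduces the methyl ester but not the potassium carboxylate, and acidification lactonises the γ-hydroxy acid without touching the stereocentre.

Step 4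
Reactants: 8 [4-(benzyloxy)-3-methoxyphenyl]methanol
Product: 9 1-(benzyloxy)-4-(bromomethyl)-2-methoxybenzene
Conditions: PBr3 (0.4 equiv), CH2Cl2, 0 °C
Reagents that add atoms: phosphorus tribromide, BrP(Br)Br
Why: Bromination of a benzylic alcohol through its phosphite ester (SN2 by bromide), done cold so the benzyl ether survives.

Step 5
Reactants: 7 (4R)-4-(4-hydroxy-3-methoxybenzyl)dihydrofuran-2(3H)-one; 9 1-(benzyloxy)-4-(bromomethyl)-2-methoxybenzene
Product: 10 (3R,4R)-3-[4-(benzyloxy)-3-methoxybenzyl]-4-(4-hydroxy-3-methoxybenzyl)dihydrofuran-2(3H)-one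
Conditions: LiN(SiMe3)2 (2.2 equiv), THF, −78 °C; then 9 (1.05 equiv), −78 to −30 °C; AcOH quench
Reagents that add atoms: none
Why: Dianion (phenoxide plus enolate) alkylation, in which the lithium enolate is C-benzylated far faster than the lithium phenoxide is O-benzylated in THF at low temperature, and the bromide approaches anti to the C4 substituent to give the trans (3R) centre.

Step 6
Reactants: 10 (3R,4R)-3-[4-(benzyloxy)-3-methoxybenzyl]-4-(4-hydroxy-3-methoxybenzyl)dihydrofuran-2(3H)-one; 11 (benzyloxy)acetaldehyde; 12 phenylboronic acid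
Product: 14 (3R,4R)-3-[4-(benzyloxy)-3-methoxybenzyl]-4-{3-[2-(benzyloxy)-1-hydroxyethyl]-4-hydroxy-5-methoxybenzyl}dihydrofuran-2(3H)-one (both carbinol epimers), via benzodioxaborin 13 (not isolated)
Conditions: 11 (1.5 equiv), 12 (1.2 equiv), EtCO2H (0.3 equiv), toluene, reflux, Dean–Stark; then 30% H2O2, THF, rt
Reagents that add atoms: none
Why: Nagata ortho-hydroxyalkylation, where the aryloxyboronate delivers the aldehyde through a six-membered transition state to the only free ortho carbon of the one free phenol, and oxidative deboronation frees the diol; the new carbinol centre is uncontrolled and is erased in step 8.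

Step 7
Reactants: 14 (3R,4R)-3-[4-(benzyloxy)-3-methoxybenzyl]-4-{3-[2-(benzyloxy)-1-hydroxyethyl]-4-hydroxy-5-methoxybenzyl}dihydrofuran-2(3H)-one
Product: 15 (3R,4R)-3-[4-(benzyloxy)-3-methoxybenzyl]-4-{3-[2-(benzyloxy)-1-(4-methylbenzenesulfonyl)ethyl]-4-hydroxy-5-methoxybenzyl}dihydrofuran-2(3H)-one (both epimers)
Conditions: TolSO2Na (3 equiv), HCO2H/H2O/THF, rt
Reagents that add atoms: sodium p-toluenesulfinate, Cc1ccc(cc1)S(=O)[O-].[Na+]
Why: Acid-promoted SN1 substitution, in which the o-hydroxybenzylic alcohol ionises with help from the ortho hydroxyl and the sulfinate sulfur captures the cation, giving the bench-stable sulfone that is the standard o-quinone methide precursor.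

Step 8
Reactants: 15 (3R,4R)-3-[4-(benzyloxy)-3-methoxybenzyl]-4-{3-[2-(benzyloxy)-1-(4-methylbenzenesulfonyl)ethyl]-4-hydroxy-5-methoxybenzyl}dihydrofuran-2(3H)-one; 1 4-(benzyloxy)-3-methoxybenzaldehyde
Product: 17 (3R,4R)-3-[4-(benzyloxy)-3-methoxybenzyl]-4-{3-[(2S)-3-(benzyloxy)-1-[4-(benzyloxy)-3-methoxyphenyl]-1-oxopropan-2-yl]-4-hydroxy-5-methoxybenzyl}dihydrofuran-2(3H)-one, via o-quinone methide 16 (not isolated)
Conditions: 1 (2 equiv), cis-2-(pentafluorophenyl)-5a,10b-dihydro-4H,6H-indeno[2,1-b][1,2,4]triazolo[4,3-d][1,4]oxazin-2-ium tetrafluoroborate (15 mol%, the appropriate enantiomer for the (S) centre), Cs2CO3 (1.2 equiv), 4 Å MS, CH2Cl2, −20 to 0 °C; cold pH 7 phosphate buffer quench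
Reagents that add atoms: none
Why: Proposed new method: the carbonate deprotonates the phenol of 15, which expels sulfinate to give o-quinone methide 16, while the chiral triazolylidene converts aldehyde 1 into its Breslow intermediate, an acyl anion equivalent whose carbon adds 1,4 to the exocyclic methide carbon (two normally electrophilic carbons are joined, driven by rearomatisation) before the carbene is released to unveil the ketone; the aminoindanol wall of the catalyst blocks one face of the enaminol, so one diastereotopic face of the methide carbon is attacked and the (S) centre is set by the catalyst, the distant lactone centres being spectators; the closest known chemistry is the carbene-mediated acylation of o-quinone methides and aza-o-quinone methides by aldehydes (racemic), combined with the enantioselective intermolecular Stetter reaction of chiral triazolylidenes.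

Step 9
Reactants: 17 (3R,4R)-3-[4-(benzyloxy)-3-methoxybenzyl]-4-{3-[(2S)-3-(benzyloxy)-1-[4-(benzyloxy)-3-methoxyphenyl]-1-oxopropan-2-yl]-4-hydroxy-5-methoxybenzyl}dihydrofuran-2(3H)-one
Product: 18 (3R,4R)-3-(4-hydroxy-3-methoxybenzyl)-4-{4-hydroxy-3-[(2S)-3-hydroxy-1-(4-hydroxy-3-methoxyphenyl)-1-oxopropan-2-yl]-5-methoxybenzyl}dihydrofuran-2(3H)-one (CNP0191394.1)
Conditions: H2 (1 bar), 10% Pd/C, EtOAc/EtOH, rt; filtration, reversed-phase purification
Reagents that add atoms: none
Why: Hydrogenolysis of the three benzyl ethers under neutral conditions, which leaves the electron-rich aryl ketone and the lactone alone and uses no acid or base that could epimerise the α-aryl ketone centre, cause retro-aldol loss of formaldehyde or close a benzofuran.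

**Compound list**

1 | 4-(benzyloxy)-3-methoxybenzaldehyde (O-benzylvanillin) | COc1cc(C=O)ccc1OCc1ccccc1 | starting material
2 | dimethyl succinate | COC(=O)CCC(=O)OC | starting material
3 | (E)-4-[4-(benzyloxy)-3-methoxyphenyl]-3-(methoxycarbonyl)but-3-enoic acid | COC(=O)/C(CC(=O)O)=C/c1ccc(OCc2ccccc2)c(OC)c1 | intermediate
4 | (3R)-4-[4-(benzyloxy)-3-methoxyphenyl]-3-(methoxycarbonyl)butanoic acid | COC(=O)[C@@H](CC(=O)O)Cc1ccc(OCc2ccccc2)c(OC)c1 | intermediate
5 | (3R)-4-(4-hydroxy-3-methoxyphenyl)-3-(methoxycarbonyl)butanoic acid | COC(=O)[C@@H](CC(=O)O)Cc1ccc(O)c(OC)c1 | intermediate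
6 | (3R)-3-(hydroxymethyl)-4-(4-hydroxy-3-methoxyphenyl)butanoic acid | OC[C@@H](CC(=O)O)Cc1ccc(O)c(OC)c1 | intermediate
7 | (4R)-4-(4-hydroxy-3-methoxybenzyl)dihydrofuran-2(3H)-one | O=C1OC[C@H](Cc2ccc(O)c(OC)c2)C1 | intermediate
8 | [4-(benzyloxy)-3-methoxyphenyl]methanol | COc1cc(CO)ccc1OCc1ccccc1 | starting material
9 | 1-(benzyloxy)-4-(bromomethyl)-2-methoxybenzene | COc1cc(CBr)ccc1OCc1ccccc1 | intermediate
10 | (3R,4R)-3-[4-(benzyloxy)-3-methoxybenzyl]-4-(4-hydroxy-3-methoxybenzyl)dihydrofuran-2(3H)-one | COc1cc(C[C@H]2C(=O)OC[C@@H]2Cc2ccc(O)c(OC)c2)ccc1OCc1ccccc1 | intermediate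
11 | (benzyloxy)acetaldehyde | O=CCOCc1ccccc1 | starting material
12 | phenylboronic acid | OB(O)c1ccccc1 | starting material
13 | (3R,4R)-3-[4-(benzyloxy)-3-methoxybenzyl]-4-({4-[(benzyloxy)methyl]-8-methoxy-2-phenyl-4H-1,3,2-benzodioxaborin-6-yl}methyl)dihydrofuran-2(3H)-one (both epimers at the dioxaborin C4) | COc1cc(C[C@H]2C(=O)OC[C@@H]2Cc2cc(OC)c3OB(c4ccccc4)OC(COCc4ccccc4)c3c2)ccc1OCc1ccccc1 | intermediate
14 | (3R,4R)-3-[4-(benzyloxy)-3-methoxybenzyl]-4-{3-[2-(benzyloxy)-1-hydroxyethyl]-4-hydroxy-5-methoxybenzyl}dihydrofuran-2(3H)-one (both carbinol epimers) | COc1cc(C[C@H]2C(=O)OC[C@@H]2Cc2cc(OC)c(O)c(C(O)COCc3ccccc3)c2)ccc1OCc1ccccc1 | intermediate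
15 | (3R,4R)-3-[4-(benzyloxy)-3-methoxybenzyl]-4-{3-[2-(benzyloxy)-1-(4-methylbenzenesulfonyl)ethyl]-4-hydroxy-5-methoxybenzyl}dihydrofuran-2(3H)-one (both epimers) | COc1cc(C[C@H]2C(=O)OC[C@@H]2Cc2cc(OC)c(O)c(C(COCc3ccccc3)S(=O)(=O)c3ccc(C)cc3)c2)ccc1OCc1ccccc1 | intermediate
16 | (3R,4R)-3-[4-(benzyloxy)-3-methoxybenzyl]-4-({3-[2-(benzyloxy)ethylidene]-5-methoxy-4-oxocyclohexa-1,5-dien-1-yl}methyl)dihydrofuran-2(3H)-one (o-quinone methide) | COc1cc(C[C@H]2C(=O)OC[C@@H]2CC2=CC(=CCOCc3ccccc3)C(=O)C(OC)=C2)ccc1OCc1ccccc1 | intermediate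
17 | (3R,4R)-3-[4-(benzyloxy)-3-methoxybenzyl]-4-{3-[(2S)-3-(benzyloxy)-1-[4-(benzyloxy)-3-methoxyphenyl]-1-oxopropan-2-yl]-4-hydroxy-5-methoxybenzyl}dihydrofuran-2(3H)-one | COc1cc(C[C@H]2C(=O)OC[C@@H]2Cc2cc(OC)c(O)c([C@@H](COCc3ccccc3)C(=O)c3ccc(OCc4ccccc4)c(OC)c3)c2)ccc1OCc1ccccc1 | intermediate
18 | (3R,4R)-3-(4-hydroxy-3-methoxybenzyl)-4-{4-hydroxy-3-[(2S)-3-hydroxy-1-(4-hydroxy-3-methoxyphenyl)-1-oxopropan-2-yl]-5-methoxybenzyl}dihydrofuran-2(3H)-one | COc1cc(C[C@H]2C(=O)OC[C@@H]2Cc2cc(OC)c(O)c([C@@H](CO)C(=O)c3ccc(O)c(OC)c3)c2)ccc1O | target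

**Count**
- Total steps: 9.
- Longest linear sequence: 8 (steps 1, 2, 3, 5, 6, 7, 8, 9 from compound 1); step 4 is a one-step side branch.

**Steps most likely to fail, with fallbacks**

Step 8 (carbene acylation of the o-quinone methide). Risks are tautomerisation of 16 to an enol ether, benzoin formation from 1, low facial selectivity, and epimerisation or loss of benzyl alcohol from 17 under base. The fallback keeps the same bond but changes the acyl anion equivalent to a nitronate under hydrogen-bond catalysis. It sets out from 15 and 9 and returns at 17. Bromide 9 with AgNO2 in Et2O at 0 °C gives (4-benzyloxy-3-methoxyphenyl)nitromethane F1. With a quinidine- or quinine-derived bifunctional squaramide (whichever leads to the 2R adduct) and aqueous NaHCO3 in CH2Cl2, F1 adds to the o-quinone methide released from 15. This gives the nitro adduct F2, which is 17 with CH–NO2 in place of C=O; the aryl-bearing centre is set by the catalyst and the nitro-bearing centre is immaterial. A buffered Nef reaction (NaOMe at 0 °C, then aqueous TiCl3/NH4OAc at pH 5–6) converts the nitro carbon into the ketone and delivers 17.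

Step 6 (ortho-hydroxyalkylation with an α-alkoxy aldehyde). Risks are self-condensation of 11 and slow reaction of the hindered guaiacol-type phenol. The fallback sets out from 10 and returns at 18. Ethyl glyoxylate and Ti(OiPr)4 in CH2Cl2 give, through the titanium phenoxide, the ortho-specific Friedel–Crafts adduct ethyl 2-hydroxy-2-aryl-acetate F3. NaBH4 in EtOH at 0 °C reduces the activated α-hydroxy ester, but not the γ-lactone, to the triol F4. TolSO2Na in HCO2H/H2O/THF gives the sulfone F5 with a free primary alcohol. The carbene acylation of step 8 with 1 then gives the (S)-ketone F6, the bis-benzyl ether of the target. H2 over Pd/C gives 18.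

Step 5 (alkylation of the unprotected phenol lactone). Risks are O-benzylation of the phenoxide and poor solubility of the dianion. The fallback sets out from 7 and returns at 10 by routing the alkylation through a silyl ether. TBSCl and imidazole in DMF give the silyl ether of 7, F7. LiN(SiMe3)2 (1.1 equiv) and 9 in THF at −78 °C give the trans-alkylated silyl ether F8. Bu4NF buffered with AcOH in THF gives 10.

**Further compounds**

F1 | step 8 | (4-benzyloxy-3-methoxyphenyl)nitromethane | COc1cc(C[N+](=O)[O-])ccc1OCc1ccccc1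
F2 | step 8 | (3R,4R)-3-[4-(benzyloxy)-3-methoxybenzyl]-4-{3-[(2R)-3-(benzyloxy)-1-[4-(benzyloxy)-3-methoxyphenyl]-1-nitropropan-2-yl]-4-hydroxy-5-methoxybenzyl}dihydrofuran-2(3H)-one (either configuration at the nitro carbon) | COc1cc(C[C@H]2C(=O)OC[C@@H]2Cc2cc(OC)c(O)c([C@@H](COCc3ccccc3)C([N+](=O)[O-])c3ccc(OCc4ccccc4)c(OC)c3)c2)ccc1OCc1ccccc1
F3 | step 6 | ethyl 2-hydroxy-2-[5-({(3R,4R)-4-[4-(benzyloxy)-3-methoxybenzyl]-5-oxotetrahydrofuran-3-yl}methyl)-2-hydroxy-3-methoxyphenyl]acetate (both carbinol epimers) | COc1cc(C[C@H]2C(=O)OC[C@@H]2Cc2cc(OC)c(O)c(C(O)C(=O)OCC)c2)ccc1OCc1ccccc1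
F4 | step 6 | (3R,4R)-3-[4-(benzyloxy)-3-methoxybenzyl]-4-[3-(1,2-dihydroxyethyl)-4-hydroxy-5-methoxybenzyl]dihydrofuran-2(3H)-one (both carbinol epimers) | COc1cc(C[C@H]2C(=O)OC[C@@H]2Cc2cc(OC)c(O)c(C(O)CO)c2)ccc1OCc1ccccc1
F5 | step 6 | (3R,4R)-3-[4-(benzyloxy)-3-methoxybenzyl]-4-{4-hydroxy-3-[2-hydroxy-1-(4-methylbenzenesulfonyl)ethyl]-5-methoxybenzyl}dihydrofuran-2(3H)-one (both epimers) | COc1cc(C[C@H]2C(=O)OC[C@@H]2Cc2cc(OC)c(O)c(C(CO)S(=O)(=O)c3ccc(C)cc3)c2)ccc1OCc1ccccc1
F6 | step 6 | (3R,4R)-3-[4-(benzyloxy)-3-methoxybenzyl]-4-{3-[(2S)-1-[4-(benzyloxy)-3-methoxyphenyl]-3-hydroxy-1-oxopropan-2-yl]-4-hydroxy-5-methoxybenzyl}dihydrofuran-2(3H)-one | COc1cc(C[C@H]2C(=O)OC[C@@H]2Cc2cc(OC)c(O)c([C@@H](CO)C(=O)c3ccc(OCc4ccccc4)c(OC)c3)c2)ccc1OCc1ccccc1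
F7 | step 5 | (4R)-4-{4-[(tert-butyldimethylsilyl)oxy]-3-methoxybenzyl}dihydrofuran-2(3H)-one | O=C1OC[C@H](Cc2ccc(O[Si](C)(C)C(C)(C)C)c(OC)c2)C1
F8 | step 5 | (3R,4R)-3-[4-(benzyloxy)-3-methoxybenzyl]-4-{4-[(tert-butyldimethylsilyl)oxy]-3-methoxybenzyl}dihydrofuran-2(3H)-one | COc1cc(C[C@H]2C(=O)OC[C@@H]2Cc2ccc(O[Si](C)(C)C(C)(C)C)c(OC)c2)ccc1OCc1ccccc1
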